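(The runs stem from a simulated flask for an exercise, noise included.)

Percent of the charge is the unit of every reading here, so the charge of a flask enters through its substrate share: the substrate as a fraction of substrate and other conformer together.

| setting | spring | ash | elm | maple | alder | birch |
|---|---|---|---|---|---|---|
| substrate | 0.11 M | 0.10 M | 0.20 M | 0.060 M | 0.10 M | 0.10 M |
| other conformer | 0.050 M | 0.0500 M | 0.0150 M | 0.100 M | 0.0500 M | 0.0250 M |
| temperature | 20 °C | 50 °C | 20 °C | 20 °C | 20 °C | 5 °C |
| remark | run made earlier |  |  |  |  |  |
| time |  | 5.0 min | 5.0 min | 5.0 min | 5.0 min | 5.0 min |

spring run (percent of the substrate and other conformer together charged)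

| time / min | target / % |
|---|---|
| 0.250 | 17 |
| 0.417 | 28 |
| 0.667 | 38 |
| 1.00 | 47 |
| 2.00 | 60 |
| 3.00 | 61 |

(standard deviation of a reading: 1.5 percentage points)

- steps that have been proposed: substrate <-> other conformer; substrate -> target; other conformer -> isomer of the product; target <-> isomer of the product
- in a conversion other conformer counts as not yet reacted
- the earlier runs do not show what temperature does; that part of a forecast is a guess

- the flasks put in order of amount of target, in percent of the substrate and other conformer together charged, best first, at 5.0 min (ash / elm / maple / alder / birch)
- the amount of target, in percent of the substrate and other conformer together charged of the flask you put first, at 5.0 min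
- the amount of target, in percent of the substrate and other conformer together charged of the flask you put last, at 5.0 min

A bench rule says that each conformer goes its own way, so target should end at the substrate share. In the spring run that share is 68.8 %, but target levels off at a reading of 61 % by 3.00 min. The rule therefore stands 7.8 percentage points too high against a scatter of 1.5 points, and its border lies already in this run. The balance of the other conformer, charged in the spring run in the smaller amount, says what the gap is. If the spring flask holds just target and isomer of the product at that reading, the isomer is 39.0 % of the charge, more than the 31.2 % charged as other conformer, so the excess began as substrate. The mended rule uses 0.887, the reading of target at its level divided by the substrate share: this is the keep share, a yield of target on the substrate charged.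

My own reckoning multiplies the keep share by each substrate share at 20 °C, where 5.0 min lies later than the 3.00 min by which the readings of the spring run level off. This gives 82.5 % for elm, 59.2 % for alder and 33.3 % for maple. Ash at 50 °C and birch at 5 °C lie outside it, since the spring run shows nothing of temperature.

The forecast gives elm > birch > alder > ash > maple, with 70 % (61 % to 84 %) for the first and 50 % (36 % to 60 %) for the last, on the ground of “partial memory of the charge”. That differs from my reckoning, which puts elm higher and maple lower.

The flasks stand ash > elm > alder > birch > maple, with ash at 92.1 % and maple at 46.5 %.

    substrate ⇌ other conformer (K = 0.200, k = 0.00402 s⁻¹, Ea = 81.0 kJ mol⁻¹, ΔH = 20.0 kJ mol⁻¹)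
    substrate → target (k = 0.0223 s⁻¹, Ea = 79.0 kJ mol⁻¹)
    other conformer → isomer of the product (k = 0.278 s⁻¹, Ea = 69.0 kJ mol⁻¹)
    target ⇌ isomer of the product (K = 0.350, k = 2.85 × 10⁻⁴ s⁻¹, Ea = 95.0 kJ mol⁻¹, ΔH = −37.0 kJ mol⁻¹)
    (constants at 20 °C)

At 5.00 min ash holds target 92.1 % and isomer of the product 7.88 %, with substrate 0 % and other conformer 0 %. The target of ash exceeds its substrate share by 25 points, material charged as other conformer, so the keep share of ash is 1.38, against the 0.887 read from the spring run at 20 °C. Elm, at 20 °C like the spring run, gives 78.6 % at 5.00 min against the reckoned 82.5 %, a keep share of 0.845.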